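**Retrosynthetic overview**

1. The plan rests on C1, which carries ring C and sits on C8a of ring A. Ring A is a 4-oxy-3,5-dimethoxyphenyl unit whose two ortho carbons are equivalent, each ortho to one methoxyl and para to the other, so either can become C4a.
2. Key disconnection C4–C4a: ring B is closed last, as an enolised 2-tetralone (C3 ketone, C4 benzyl ester), by rhodium carbenoid substitution of ring A by a diazo keto ester. Rings A, C and D arrive intact.
3. Forward from the tetralone: the ester blocks C4, so the dianion is benzylated at C2 with the ring D bromide. DDQ then aromatises ring B, hydroxide frees the ring C phenol, and hydrogenolysis removes the benzyl groups and, by decarboxylation, the C4 carboxyl.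
4. Back from the diazo keto ester: diazo transfer, malonate chain extension of a 3,3-diarylpropanoic acid, and before that addition of the ring A Grignard reagent to the ring C arylidene Meldrum's acid (C1–C8a bond).
5. Design points: the ring C 4-oxygen is carried as a tosylate, not an ether, so that the ipso carbon of ring C (ortho to its methoxyl, para to that oxygen) cannot rival ring A in the carbenoid step. The C4 ester is benzyl so that this flanked ester leaves by hydrogenolysis and not by saponification.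

Key step: step 8

Remark: locants C1 to C8a are those of the target naphthalene throughout; the target has no stereocentre, so every sp3 intermediate is racemic (one enantiomer drawn) and rotation about the C1–ring C bond is left unspecified, as in the target. "Tosyloxy" means 4-methylbenzenesulfonyloxy.

**Route**

Step 1
Reactants: 1 4-hydroxy-2-methoxybenzaldehyde
Product: 2 4-formyl-3-methoxyphenyl 4-methylbenzenesulfonate
Conditions: TsCl, K2CO3, acetone, reflux
Reagents that add atoms: 4-toluenesulfonyl chloride, Cc1ccc(cc1)S(=O)(=O)Cl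
Why: O-sulfonylation of the phenoxide should give an arenesulfonate that withdraws the oxygen lone pair from ring C for step 8 and is inert to every step before step 12.

Step 2
Reactants: 2 4-formyl-3-methoxyphenyl 4-methylbenzenesulfonate; 3 Meldrum's acid
Product: 4 4-[(2,2-dimethyl-4,6-dioxo-1,3-dioxan-5-ylidene)methyl]-3-methoxyphenyl 4-methylbenzenesulfonate
Conditions: piperidine (cat.), AcOH (cat.), toluene, rt
Reagents that add atoms: none
Why: Knoevenagel condensation of a non-enolisable aryl aldehyde with the acidic methylene of Meldrum's acid should give the arylidene, which normally crystallises.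

Step 3
Reactants: 5 4-bromo-2,6-dimethoxyphenol
Product: 6 2-(benzyloxy)-5-bromo-1,3-dimethoxybenzene
Conditions: BnBr, K2CO3, DMF, 60 °C
Reagents that add atoms: benzyl bromide, BrCc1ccccc1
Why: Williamson etherification of the flanked but acidic phenol should proceed cleanly in a dipolar aprotic solvent.

Step 4
Reactants: 6 2-(benzyloxy)-5-bromo-1,3-dimethoxybenzene; 4 4-[(2,2-dimethyl-4,6-dioxo-1,3-dioxan-5-ylidene)methyl]-3-methoxyphenyl 4-methylbenzenesulfonate
Product: 8 4-{[4-(benzyloxy)-3,5-dimethoxyphenyl](2,2-dimethyl-4,6-dioxo-1,3-dioxan-5-yl)methyl}-3-methoxyphenyl 4-methylbenzenesulfonate (racemic), via Grignard reagent 7 (not isolated)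
Conditions: Mg, THF, 40 °C; then 4, THF, −40 → 0 °C; 1 M HCl
Reagents that add atoms: none
Why: Grignard formation followed by uncatalysed conjugate addition to the doubly activated arylidene Meldrum's acid, which is far more electrophilic than the aryl sulfonate, should form the C1–C8a bond; the new stereocentre at the future C1 forms without control and is erased in step 11.

Step 5
Reactants: 8 4-{[4-(benzyloxy)-3,5-dimethoxyphenyl](2,2-dimethyl-4,6-dioxo-1,3-dioxan-5-yl)methyl}-3-methoxyphenyl 4-methylbenzenesulfonate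
Product: 9 3-[4-(benzyloxy)-3,5-dimethoxyphenyl]-3-[2-methoxy-4-(tosyloxy)phenyl]propanoic acid (racemic)
Conditions: DMF–H2O (10:1), 100 °C
Reagents that add atoms: water, O
Why: Hydrolytic opening of the Meldrum's acid ring followed by thermal decarboxylation of the malonic acid should give the acid under near-neutral conditions that spare the sulfonate and the benzyl ether.

Step 6
Reactants: 9 3-[4-(benzyloxy)-3,5-dimethoxyphenyl]-3-[2-methoxy-4-(tosyloxy)phenyl]propanoic acid; 10 3-(benzyloxy)-3-oxopropanoic acid (monobenzyl malonate)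
Product: 12 benzyl 5-[4-(benzyloxy)-3,5-dimethoxyphenyl]-5-[2-methoxy-4-(tosyloxy)phenyl]-3-oxopentanoate (racemic), via acyl imidazolide 11 (not isolated)
Conditions: CDI, THF, rt; then 10, MgCl2, Et3N, THF–MeCN, rt → 45 °C; 1 M HCl
Reagents that add atoms: none
Why: Masamune–Brooks homologation, in which the acyl imidazolide is C-acylated by the magnesium enolate of the malonate half-ester and the adduct decarboxylates, should give the β-keto ester.

Step 7
Reactants: 12 benzyl 5-[4-(benzyloxy)-3,5-dimethoxyphenyl]-5-[2-methoxy-4-(tosyloxy)phenyl]-3-oxopentanoate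
Product: 13 benzyl 5-[4-(benzyloxy)-3,5-dimethoxyphenyl]-2-diazo-5-[2-methoxy-4-(tosyloxy)phenyl]-3-oxopentanoate (racemic)
Conditions: 4-acetamidobenzenesulfonyl azide, Et3N, MeCN, 0 °C → rt
Reagents that add atoms: 4-acetamidobenzenesulfonyl azide, CC(=O)Nc1ccc(cc1)S(=O)(=O)N=[N+]=[N-]
Why: Regitz diazo transfer to the active methylene of a β-keto ester is general and should tolerate every other group present.

Step 8
Reactants: 13 benzyl 5-[4-(benzyloxy)-3,5-dimethoxyphenyl]-2-diazo-5-[2-methoxy-4-(tosyloxy)phenyl]-3-oxopentanoate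
Product: 14 benzyl 6-(benzyloxy)-3-hydroxy-5,7-dimethoxy-1-[2-methoxy-4-(tosyloxy)phenyl]-1,2-dihydronaphthalene-4-carboxylate (racemic; enol form of the 2-tetralone ester)
Conditions: Rh2(OAc)4 (1 mol%), CH2Cl2, 40 °C, slow addition of 13
Reagents that add atoms: none
Why: Rh2(OAc)4 should expel N2 from 13 to give an electrophilic rhodium carbenoid at C4 that attacks an ortho carbon of ring A, and the arenium/rhodium-enolate zwitterion then loses the metal and a proton to restore the arene with the new C4–C4a bond. The closest known reaction type is the Rh2(OAc)4-catalysed aromatic substitution of 2-diazo-3-oxo-5-arylpentanoates (and of 1-diazo-4-arylbutan-2-ones) to 2-tetralones. Ring B closes in the six-membered mode (C4, C3, C2, C1, C8a, C4a) and the product rests as the hydrogen-bonded enol; no stereocentre is created, and racemic C1 is later erased. The step needs site selectivity (ring A against ring C) and mode selectivity (substitution against ipso addition leading to spiro or cycloheptatriene products). Ring A secures the first through its two equivalent ortho carbons, each ortho to one methoxyl and para to the other, while its ipso carbon gains little from the C6 benzyloxy group, which is twisted between two methoxyls; ring C is disarmed because its only free ortho carbon is meta to both oxygens and its ipso carbon is para to the electron-poor tosyloxy group. No C–H is placed for five-membered insertion, since the chain ends at the diaryl-substituted C1.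

Step 9
Reactants: 15 [4-(benzyloxy)-3-methoxyphenyl]methanol
Product: 16 1-(benzyloxy)-4-(bromomethyl)-2-methoxybenzene
Conditions: PBr3, Et2O, 0 °C; used at once
Reagents that add atoms: phosphorus tribromide, BrP(Br)Br
Why: Bromide displacement on the phosphite ester of a benzylic alcohol (SN2) should give the ring D bromide, which is used fresh because it is electron-rich and labile.

Step 10
Reactants: 14 benzyl 6-(benzyloxy)-3-hydroxy-5,7-dimethoxy-1-[2-methoxy-4-(tosyloxy)phenyl]-1,2-dihydronaphthalene-4-carboxylate; 16 1-(benzyloxy)-4-(bromomethyl)-2-methoxybenzene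
Product: 18 benzyl 6-(benzyloxy)-2-[4-(benzyloxy)-3-methoxybenzyl]-3-hydroxy-5,7-dimethoxy-1-[2-methoxy-4-(tosyloxy)phenyl]-1,2-dihydronaphthalene-4-carboxylate (racemic; 1,2-trans drawn), via dilithium dianion 17 (not isolated)
Conditions: LiN(i-Pr)2 (LDA, 2.1 equiv), THF, −78 → −20 °C; then 16, −78 → 0 °C; 1 M HCl
Reagents that add atoms: none
Why: Weiler dianion alkylation should remove the enol O–H and then C2–H, and the more basic C2 carbanion is benzylated while C4 stays blocked as the stabilised enolate; attack anti to the C1 aryl group should favour the 1,2-trans isomer, though either isomer serves.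

Step 11
Reactants: 18 benzyl 6-(benzyloxy)-2-[4-(benzyloxy)-3-methoxybenzyl]-3-hydroxy-5,7-dimethoxy-1-[2-methoxy-4-(tosyloxy)phenyl]-1,2-dihydronaphthalene-4-carboxylate
Product: 19 benzyl 6-(benzyloxy)-2-[4-(benzyloxy)-3-methoxybenzyl]-3-hydroxy-5,7-dimethoxy-1-[2-methoxy-4-(tosyloxy)phenyl]naphthalene-4-carboxylate
Conditions: DDQ (1.05 equiv), 1,4-dioxane, rt
Reagents that add atoms: none
Why: Quinone dehydrogenation should occur by hydride abstraction from the doubly benzylic C1–H of the enol and proton loss from C2, driven by formation of the naphthalene, with one equivalent of oxidant used to spare the new diarylmethane CH2 and the benzyl ethers.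

Step 12
Reactants: 19 benzyl 6-(benzyloxy)-2-[4-(benzyloxy)-3-methoxybenzyl]-3-hydroxy-5,7-dimethoxy-1-[2-methoxy-4-(tosyloxy)phenyl]naphthalene-4-carboxylate
Product: 20 benzyl 6-(benzyloxy)-2-[4-(benzyloxy)-3-methoxybenzyl]-3-hydroxy-1-(4-hydroxy-2-methoxyphenyl)-5,7-dimethoxynaphthalene-4-carboxylate
Conditions: KOH, 1,4-dioxane–H2O, 80 °C, argon; then 1 M HCl
Reagents that add atoms: none
Why: Hydroxide attack at sulfur (S–O cleavage of an aryl sulfonate) should free the ring C phenol, while the C4 ester, flanked by the C3 oxide and the peri C5 methoxyl, should resist acyl substitution, and any ester lost here would only anticipate the decarboxylation of step 13.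

Step 13
Reactants: 20 benzyl 6-(benzyloxy)-2-[4-(benzyloxy)-3-methoxybenzyl]-3-hydroxy-1-(4-hydroxy-2-methoxyphenyl)-5,7-dimethoxynaphthalene-4-carboxylate
Product: 22 1-(4-hydroxy-2-methoxyphenyl)-2-(4-hydroxy-3-methoxybenzyl)-5,7-dimethoxynaphthalene-3,6-diol (CNP0000246.0), via naphthoic acid 21 (not isolated)
Conditions: H2 (1 atm), 10% Pd/C, THF–MeOH, rt; filter under argon; then 60 °C
Reagents that add atoms: none
Why: Hydrogenolysis over Pd/C should cleave the benzyl ester and both benzyl ethers, and the liberated 2-hydroxy-1-naphthoic acid type, electron-rich and strained by the peri methoxyl, should lose CO2 on gentle warming by ipso protonation (thermal decarboxylation).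

**Compound list**

1 | 4-hydroxy-2-methoxybenzaldehyde | COc1cc(O)ccc1C=O | starting material
2 | 4-formyl-3-methoxyphenyl 4-methylbenzenesulfonate | COc1cc(OS(=O)(=O)c2ccc(C)cc2)ccc1C=O | intermediate
3 | Meldrum's acid (2,2-dimethyl-1,3-dioxane-4,6-dione) | CC1(C)OC(=O)CC(=O)O1 | starting material
4 | 4-[(2,2-dimethyl-4,6-dioxo-1,3-dioxan-5-ylidene)methyl]-3-methoxyphenyl 4-methylbenzenesulfonate | CC1(C)OC(=O)C(=Cc2ccc(OS(=O)(=O)c3ccc(C)cc3)cc2OC)C(=O)O1 | intermediate
5 | 4-bromo-2,6-dimethoxyphenol | COc1cc(Br)cc(OC)c1O | starting material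
6 | 2-(benzyloxy)-5-bromo-1,3-dimethoxybenzene | COc1cc(Br)cc(OC)c1OCc1ccccc1 | intermediate
7 | [4-(benzyloxy)-3,5-dimethoxyphenyl]magnesium bromide | COc1cc([Mg]Br)cc(OC)c1OCc1ccccc1 | intermediate
8 | 4-{[4-(benzyloxy)-3,5-dimethoxyphenyl](2,2-dimethyl-4,6-dioxo-1,3-dioxan-5-yl)methyl}-3-methoxyphenyl 4-methylbenzenesulfonate (racemic) | CC1(C)OC(=O)C(C(=O)O1)[C@@H](c1cc(OC)c(OCc2ccccc2)c(OC)c1)c1ccc(OS(=O)(=O)c2ccc(C)cc2)cc1OC | intermediate
9 | 3-[4-(benzyloxy)-3,5-dimethoxyphenyl]-3-[2-methoxy-4-(tosyloxy)phenyl]propanoic acid (racemic) | OC(=O)C[C@@H](c1cc(OC)c(OCc2ccccc2)c(OC)c1)c1ccc(OS(=O)(=O)c2ccc(C)cc2)cc1OC | intermediate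
10 | 3-(benzyloxy)-3-oxopropanoic acid (monobenzyl malonate) | OC(=O)CC(=O)OCc1ccccc1 | starting material
11 | 3-[4-(benzyloxy)-3,5-dimethoxyphenyl]-1-(imidazol-1-yl)-3-[2-methoxy-4-(tosyloxy)phenyl]propan-1-one (acyl imidazolide; racemic) | O=C(C[C@@H](c1cc(OC)c(OCc2ccccc2)c(OC)c1)c1ccc(OS(=O)(=O)c2ccc(C)cc2)cc1OC)n1ccnc1 | intermediate
12 | benzyl 5-[4-(benzyloxy)-3,5-dimethoxyphenyl]-5-[2-methoxy-4-(tosyloxy)phenyl]-3-oxopentanoate (racemic) | O=C(OCc1ccccc1)CC(=O)C[C@@H](c1cc(OC)c(OCc2ccccc2)c(OC)c1)c1ccc(OS(=O)(=O)c2ccc(C)cc2)cc1OC | intermediate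
13 | benzyl 5-[4-(benzyloxy)-3,5-dimethoxyphenyl]-2-diazo-5-[2-methoxy-4-(tosyloxy)phenyl]-3-oxopentanoate (racemic) | O=C(OCc1ccccc1)C(=[N+]=[N-])C(=O)C[C@@H](c1cc(OC)c(OCc2ccccc2)c(OC)c1)c1ccc(OS(=O)(=O)c2ccc(C)cc2)cc1OC | intermediate
14 | benzyl 6-(benzyloxy)-3-hydroxy-5,7-dimethoxy-1-[2-methoxy-4-(tosyloxy)phenyl]-1,2-dihydronaphthalene-4-carboxylate (racemic) | O=C(OCc1ccccc1)C1=C(O)C[C@H](c2ccc(OS(=O)(=O)c3ccc(C)cc3)cc2OC)c2cc(OC)c(OCc3ccccc3)c(OC)c12 | intermediate
15 | [4-(benzyloxy)-3-methoxyphenyl]methanol | COc1cc(CO)ccc1OCc1ccccc1 | starting material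
16 | 1-(benzyloxy)-4-(bromomethyl)-2-methoxybenzene | COc1cc(CBr)ccc1OCc1ccccc1 | intermediate
17 | dilithium dianion of 14 (enolate oxygen on C3, carbanion at C2; racemic) | [Li+].[Li+].O=C(OCc1ccccc1)C1=C([O-])[CH-][C@H](c2ccc(OS(=O)(=O)c3ccc(C)cc3)cc2OC)c2cc(OC)c(OCc3ccccc3)c(OC)c12 | intermediate
18 | benzyl 6-(benzyloxy)-2-[4-(benzyloxy)-3-methoxybenzyl]-3-hydroxy-5,7-dimethoxy-1-[2-methoxy-4-(tosyloxy)phenyl]-1,2-dihydronaphthalene-4-carboxylate (racemic; 1,2-trans drawn) | O=C(OCc1ccccc1)C1=C(O)[C@@H](Cc2ccc(OCc3ccccc3)c(OC)c2)[C@H](c2ccc(OS(=O)(=O)c3ccc(C)cc3)cc2OC)c2cc(OC)c(OCc3ccccc3)c(OC)c12 | intermediate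
19 | benzyl 6-(benzyloxy)-2-[4-(benzyloxy)-3-methoxybenzyl]-3-hydroxy-5,7-dimethoxy-1-[2-methoxy-4-(tosyloxy)phenyl]naphthalene-4-carboxylate | O=C(OCc1ccccc1)c1c(O)c(Cc2ccc(OCc3ccccc3)c(OC)c2)c(-c2ccc(OS(=O)(=O)c3ccc(C)cc3)cc2OC)c2cc(OC)c(OCc3ccccc3)c(OC)c12 | intermediate
20 | benzyl 6-(benzyloxy)-2-[4-(benzyloxy)-3-methoxybenzyl]-3-hydroxy-1-(4-hydroxy-2-methoxyphenyl)-5,7-dimethoxynaphthalene-4-carboxylate | O=C(OCc1ccccc1)c1c(O)c(Cc2ccc(OCc3ccccc3)c(OC)c2)c(-c2ccc(O)cc2OC)c2cc(OC)c(OCc3ccccc3)c(OC)c12 | intermediate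
21 | 3,6-dihydroxy-2-(4-hydroxy-3-methoxybenzyl)-1-(4-hydroxy-2-methoxyphenyl)-5,7-dimethoxynaphthalene-4-carboxylic acid | OC(=O)c1c(O)c(Cc2ccc(O)c(OC)c2)c(-c2ccc(O)cc2OC)c2cc(OC)c(O)c(OC)c12 | intermediate
22 | 1-(4-hydroxy-2-methoxyphenyl)-2-(4-hydroxy-3-methoxybenzyl)-5,7-dimethoxynaphthalene-3,6-diol (CNP0000246.0) | COc1cc(Cc2c(O)cc3c(OC)c(O)c(OC)cc3c2-c2ccc(O)cc2OC)ccc1O | target

**Step count and risks**

Total step count: 13. Longest linear sequence: 11 steps (steps 1, 2, 4, 5, 6, 7, 8, 10, 11, 12, 13).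

Steps most likely to fail:

Step 8. The carbenoid may add across an ipso–ortho bond and ring-expand to a cycloheptatriene, be captured by the ortho-methoxyl oxygen of ring C as an oxonium ylide, or dimerise, instead of substituting ring A. The fallback sets out from 9 and comes back to the route at 14. Oxalyl chloride with catalytic DMF in CH2Cl2 should convert 9 into 3-[4-(benzyloxy)-3,5-dimethoxyphenyl]-3-[2-methoxy-4-(tosyloxy)phenyl]propanoyl chloride F1. Excess diazomethane in Et2O at 0 °C should then give 4-[4-(benzyloxy)-3,5-dimethoxyphenyl]-1-diazo-4-[2-methoxy-4-(tosyloxy)phenyl]butan-2-one F2. TFA in CH2Cl2 at −20 °C should protonate the diazo carbon, and ring A, still the most nucleophilic arene, displaces N2 through its ortho carbon. This is acid-promoted aryl participation, a cationic Friedel–Crafts alkylation with no metal carbenoid, and should give 6-(benzyloxy)-5,7-dimethoxy-1-[2-methoxy-4-(tosyloxy)phenyl]-1,4-dihydronaphthalen-3(2H)-one F3. NaH and dibenzyl carbonate in THF at reflux should then carboxylate the conjugated C4 enolate under thermodynamic control and return 14.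

Step 11. The oxidant may go on to abstract hydride from the new diarylmethane CH2 or from the benzyl ether methylenes, or oxidise the ortho-alkyl naphthol to a quinone methide. The fallback sets out from 18 and comes back at 19. A second dianion formation with LiN(i-Pr)2 (2.2 equiv, THF, −78 °C) and quenching with PhSeBr should place selenium at C2 anti to the C1 aryl group, giving benzyl 6-(benzyloxy)-2-[4-(benzyloxy)-3-methoxybenzyl]-3-hydroxy-5,7-dimethoxy-1-[2-methoxy-4-(tosyloxy)phenyl]-2-(phenylselanyl)-1,2-dihydronaphthalene-4-carboxylate F4. H2O2 in CH2Cl2–pyridine at 0 °C should oxidise selenium, and syn elimination of the selenoxide toward the cis C1–H (or toward the benzylic CH2, whose exocyclic alkene tautomerises) should give 19 with no hydride-abstracting oxidant present.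

Step 10. The second deprotonation may be incomplete, the enolate oxygen may be alkylated, or the electron-rich benzylic bromide may be lost by self-condensation before it meets the hindered C2 carbanion. The fallback sets out from 14 and comes back at 19, so it also bypasses step 11. The dianion 17 is made as before and treated at −78 °C with commercial 4-(benzyloxy)-3-methoxybenzaldehyde, a hard and fast electrophile that cannot O-alkylate. The lithium aldol should give benzyl 6-(benzyloxy)-2-{[4-(benzyloxy)-3-methoxyphenyl](hydroxy)methyl}-3-hydroxy-5,7-dimethoxy-1-[2-methoxy-4-(tosyloxy)phenyl]-1,2-dihydronaphthalene-4-carboxylate F5 as a mixture of diastereomers. TsOH (cat.) in toluene at 60 °C should dehydrate it to benzyl 6-(benzyloxy)-2-[4-(benzyloxy)-3-methoxybenzylidene]-3-hydroxy-5,7-dimethoxy-1-[2-methoxy-4-(tosyloxy)phenyl]-1,2-dihydronaphthalene-4-carboxylate F6. F6 is a non-aromatic tautomer of 19 and should isomerise to it under the same conditions (or with a trace of DBU) by shift of the C1 hydrogen to the exocyclic carbon.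

**Further compounds**

F1 | step 8 | 3-[4-(benzyloxy)-3,5-dimethoxyphenyl]-3-[2-methoxy-4-(tosyloxy)phenyl]propanoyl chloride (racemic) | ClC(=O)C[C@@H](c1cc(OC)c(OCc2ccccc2)c(OC)c1)c1ccc(OS(=O)(=O)c2ccc(C)cc2)cc1OC
F2 | step 8 | 4-[4-(benzyloxy)-3,5-dimethoxyphenyl]-1-diazo-4-[2-methoxy-4-(tosyloxy)phenyl]butan-2-one (racemic) | [N-]=[N+]=CC(=O)C[C@@H](c1cc(OC)c(OCc2ccccc2)c(OC)c1)c1ccc(OS(=O)(=O)c2ccc(C)cc2)cc1OC
F3 | step 8 | 6-(benzyloxy)-5,7-dimethoxy-1-[2-methoxy-4-(tosyloxy)phenyl]-1,4-dihydronaphthalen-3(2H)-one (racemic) | O=C1Cc2c(OC)c(OCc3ccccc3)c(OC)cc2[C@@H](c2ccc(OS(=O)(=O)c3ccc(C)cc3)cc2OC)C1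
F4 | step 11 | benzyl 6-(benzyloxy)-2-[4-(benzyloxy)-3-methoxybenzyl]-3-hydroxy-5,7-dimethoxy-1-[2-methoxy-4-(tosyloxy)phenyl]-2-(phenylselanyl)-1,2-dihydronaphthalene-4-carboxylate (racemic; selenium trans to the C1 aryl group) | O=C(OCc1ccccc1)C1=C(O)[C@@](Cc2ccc(OCc3ccccc3)c(OC)c2)([Se]c2ccccc2)[C@H](c2ccc(OS(=O)(=O)c3ccc(C)cc3)cc2OC)c2cc(OC)c(OCc3ccccc3)c(OC)c12
F5 | step 10 | benzyl 6-(benzyloxy)-2-{[4-(benzyloxy)-3-methoxyphenyl](hydroxy)methyl}-3-hydroxy-5,7-dimethoxy-1-[2-methoxy-4-(tosyloxy)phenyl]-1,2-dihydronaphthalene-4-carboxylate (racemic; 1,2-trans drawn, carbinol centre unassigned) | O=C(OCc1ccccc1)C1=C(O)[C@@H](C(O)c2ccc(OCc3ccccc3)c(OC)c2)[C@H](c2ccc(OS(=O)(=O)c3ccc(C)cc3)cc2OC)c2cc(OC)c(OCc3ccccc3)c(OC)c12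
F6 | step 10 | benzyl 6-(benzyloxy)-2-[4-(benzyloxy)-3-methoxybenzylidene]-3-hydroxy-5,7-dimethoxy-1-[2-methoxy-4-(tosyloxy)phenyl]-1,2-dihydronaphthalene-4-carboxylate (racemic; E isomer drawn) | O=C(OCc1ccccc1)C1=C(O)/C(=C/c2ccc(OCc3ccccc3)c(OC)c2)[C@H](c2ccc(OS(=O)(=O)c3ccc(C)cc3)cc2OC)c2cc(OC)c(OCc3ccccc3)c(OC)c12
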